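**Plan**

- Retrosynthesis: the C-6 hydroxyl of unit B (the 5-aryloxy-6,7-dihydroxycoumarin) is removed first (C6–O bond). The pyranone of unit B is then opened at C4a–C4 and O1–C2, releasing ethyl propiolate. Last, the diaryl ether between the C-6 oxygen of unit A (the 7-hydroxycoumarin) and C-5 of unit B is cut, and three O-methyl groups are taken off.
- Enabling feature: without its C-6 hydroxyl, the benzene ring of unit B is a 5-aryloxyresorcinol with a mirror plane. C-4a lies between C-5 (aryloxy) and C-8a (O-1) and para to the C-7 oxygen, so it is one of two equivalent carbons ortho to one hydroxyl and para to the other. That is the position where a phenol adds to a propiolate and then lactonises.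
- Forward order: the coumarin of unit A is bought ready-made. The diaryl ether is made first, the phenols are unmasked, the pyranone ring of unit B is closed third, and the C-6 hydroxyl is introduced last, para to the O-1 phenoxide of the opened lactone.
- Stereochemistry: the target has no stereocentre. The cis C3=C4 alkene of each pyranone is fixed by the ring (trans hydroarylation in the key step, Z-cinnamate retained through the last step).

Key step: step 3

Remark: isoscopoletin is treated as a commercially available compound; the target is achiral, so no configuration has to be set.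

**Route**

Step 1
Reactants: 1 isoscopoletin (6-hydroxy-7-methoxy-2H-chromen-2-one); 2 3,5-dimethoxyphenylboronic acid
Product: 3 6-(3,5-dimethoxyphenoxy)-7-methoxy-2H-chromen-2-one
Conditions: 2 (2.5 equiv), Cu(OAc)2 (0.3 equiv), pyridine, 4 Å MS, CH2Cl2, O2 (1 atm), rt
Reagents that add atoms: none
Why: Chan–Lam oxidative C–O coupling, in which the aryl group is transferred from boron to the copper phenoxide and the diaryl ether is released by reductive elimination from trivalent copper, with O2 returning the metal to divalent copper; the unhindered meta,meta-disubstituted boronic acid is used in excess and the lactone and the ortho-methoxy group are inert at room temperature.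

Step 2
Reactants: 3 6-(3,5-dimethoxyphenoxy)-7-methoxy-2H-chromen-2-one
Product: 4 6-(3,5-dihydroxyphenoxy)-7-hydroxy-2H-chromen-2-one
Conditions: BBr3 (8 equiv), CH2Cl2, −78 °C → rt; ice-water quench
Reagents that add atoms: none
Why: BBr3 cleavage of aryl methyl ethers (boron–oxygen adduct, then bromide attack at the methyl carbon) removes all three methyl groups, while the diaryl ether, which offers no sp3 carbon to bromide, and the coumarin lactone survive, as is usual in the demethylation of methoxycoumarins.

Step 3
Reactants: 4 6-(3,5-dihydroxyphenoxy)-7-hydroxy-2H-chromen-2-one; 5 ethyl propiolate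
Product: 7 7-hydroxy-5-[(7-hydroxy-2-oxo-2H-chromen-6-yl)oxy]-2H-chromen-2-one, via (Z)-aryl acrylate ester 6 (not isolated)
Conditions: 5 (1.1 equiv), Pd(OAc)2 (5 mol%), TFA/CH2Cl2, 0 °C → rt
Reagents that add atoms: none
Why: In TFA, Pd(OAc)2 is converted into a cationic, strongly electrophilic trifluoroacetate of divalent palladium that palladates the electron-rich resorcinol ring (or, equivalently, activates the coordinated alkyne towards Friedel–Crafts attack by that ring); insertion of ethyl propiolate with net trans addition and protonolysis of the vinyl–palladium bond by TFA give the (Z)-acrylate 6, in which C4a–C4 is formed and the ester lies cis to the arene. The closest known reaction is the palladium-catalysed hydroarylation of propiolates by phenols to coumarins, a mild Pechmann equivalent established for resorcinol-, phloroglucinol- and 3,5-dimethoxyphenol-type substrates. The pyranone ring then closes by 6-exo-trig acyl substitution of the ethyl ester by the adjacent hydroxyl (lactonisation, O1–C2 formed, ethanol lost). No stereocentre is created, and the only geometric requirement, the cis alkene, follows from the trans hydroarylation and is locked by the ring. The step needs (a) ring selectivity, secured because unit A is a pyranone-deactivated arene while the resorcinol ring carries three oxygen donors, and (b) site selectivity, secured because the two carbons between hydroxyl and aryloxy are para to a hydroxyl and equivalent through the mirror plane of the ring, whereas the carbon between the two hydroxyls is para only to the weakly donating coumarinyloxy oxygen. Over-annulation is held back by using about one equivalent of 5, since the new pyranone deactivates ring B.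

Step 4
Reactants: 7 7-hydroxy-5-[(7-hydroxy-2-oxo-2H-chromen-6-yl)oxy]-2H-chromen-2-one
Product: 11 6,7-dihydroxy-5-[(7-hydroxy-2-oxo-2H-chromen-6-yl)oxy]-2H-chromen-2-one, via ring-opened hexasodium bis(coumarinate) 8 (not isolated), via heptasodium C-6 aryl sulfate 9 (not isolated), via relactonised aryl hydrogen sulfate 10 (not isolated)
Conditions: 2 M aq NaOH, N2, 50 °C then 5 °C; K2S2O8 (1.1 equiv), 5 °C → rt; then HCl to pH 1, 90 °C
Reagents that add atoms: potassium peroxodisulfate K2S2O8, [K+].[K+].[O-]S(=O)(=O)OOS(=O)(=O)[O-]
Why: Elbs persulfate oxidation, in which alkali opens both lactones and the phenoxide liberated from O-1 of unit B attacks the peroxide oxygen of peroxodisulfate through its para carbon C-6 (the only unsubstituted position para to a phenoxide in the whole molecule), giving an aryl sulfate that is shielded from further oxidation and is hydrolysed by hot dilute HCl while both (Z)-2-hydroxycinnamic acids relactonise, the same course by which 5,7-dioxygenated and 7-hydroxy coumarins are known to be converted into their 6-hydroxy derivatives.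

**Compound list**

1 | isoscopoletin (6-hydroxy-7-methoxy-2H-chromen-2-one) | COc1cc2oc(=O)ccc2cc1O | starting material
2 | 3,5-dimethoxyphenylboronic acid | COc1cc(OC)cc(B(O)O)c1 | starting material
3 | 6-(3,5-dimethoxyphenoxy)-7-methoxy-2H-chromen-2-one | COc1cc(OC)cc(Oc2cc3ccc(=O)oc3cc2OC)c1 | intermediate
4 | 6-(3,5-dihydroxyphenoxy)-7-hydroxy-2H-chromen-2-one | O=c1ccc2cc(Oc3cc(O)cc(O)c3)c(O)cc2o1 | intermediate
5 | ethyl propiolate | C#CC(=O)OCC | starting material
6 | ethyl (2Z)-3-{2,4-dihydroxy-6-[(7-hydroxy-2-oxo-2H-chromen-6-yl)oxy]phenyl}prop-2-enoate | CCOC(=O)/C=C\c1c(O)cc(O)cc1Oc1cc2ccc(=O)oc2cc1O | intermediate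
7 | 7-hydroxy-5-[(7-hydroxy-2-oxo-2H-chromen-6-yl)oxy]-2H-chromen-2-one | O=c1ccc2cc(Oc3cc(O)cc4oc(=O)ccc34)c(O)cc2o1 | intermediate
8 | hexasodium (2Z)-3-[2-{5-[(1Z)-2-carboxylatoethenyl]-2,4-dioxidophenoxy}-4,6-dioxidophenyl]prop-2-enoate (both lactones of 7 opened, all phenols ionised) | [Na+].[Na+].[Na+].[Na+].[Na+].[Na+].[O-]C(=O)/C=C\c1cc(Oc2cc([O-])cc([O-])c2/C=C\C([O-])=O)c([O-])cc1[O-] | intermediate
9 | heptasodium (2Z)-3-[2-{5-[(1Z)-2-carboxylatoethenyl]-2,4-dioxidophenoxy}-4,6-dioxido-3-(sulfonatooxy)phenyl]prop-2-enoate (drawn as the all-sodium salt) | [Na+].[Na+].[Na+].[Na+].[Na+].[Na+].[Na+].[O-]C(=O)/C=C\c1cc(Oc2c(OS(=O)(=O)[O-])c([O-])cc([O-])c2/C=C\C([O-])=O)c([O-])cc1[O-] | intermediate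
10 | 7-hydroxy-5-[(7-hydroxy-2-oxo-2H-chromen-6-yl)oxy]-2-oxo-2H-chromen-6-yl hydrogen sulfate | O=c1ccc2cc(Oc3c(OS(=O)(=O)O)c(O)cc4oc(=O)ccc34)c(O)cc2o1 | intermediate
11 | 6,7-dihydroxy-5-[(7-hydroxy-2-oxo-2H-chromen-6-yl)oxy]-2H-chromen-2-one (CNP0197949.0) | O=c1ccc2cc(Oc3c(O)c(O)cc4oc(=O)ccc34)c(O)cc2o1 | target

**Totals**

Total step count: 4. Longest linear sequence: 4 steps (1 → 3 → 4 → 7 → 11).

**Steps most likely to fail**

Step 4 (Elbs oxidation).
- What may go wrong: persulfate hydroxylations often stop at partial conversion. One-electron oxidation of the very electron-rich polyphenoxide could lead to oxidative coupling and dark polymeric material. Some attack ortho to a phenoxide (C-8 of either unit) could compete. Isomerisation of a cis-cinnamate to the trans acid during the alkaline phase would prevent relactonisation.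
- Fallback: carry the C-6 oxygen of unit B in from the start and keep the same palladium annulation. It sets out from 1 and comes back to the route at 11.
- Ullmann-type etherification of 1 with commercial 3-bromo-4,5-dimethoxybenzaldehyde (CuCl as the source of monovalent copper, 2,2,6,6-tetramethylheptane-3,5-dione, Cs2CO3, NMP, 120 °C) should give 3,4-dimethoxy-5-[(7-methoxy-2-oxo-2H-chromen-6-yl)oxy]benzaldehyde F1.
- Baeyer–Villiger oxidation of this electron-rich aldehyde (mCPBA, CH2Cl2) should give 3,4-dimethoxy-5-[(7-methoxy-2-oxo-2H-chromen-6-yl)oxy]phenyl formate F2.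
- Mild methanolysis (Et3N, MeOH) should free 6-(5-hydroxy-2,3-dimethoxyphenoxy)-7-methoxy-2H-chromen-2-one F3.
- Treatment of this phenol with 5 under Pd(OAc)2/TFA should add the propiolate at the carbon ortho to the hydroxyl, next to the aryloxy group and para to a methoxy group. This passes through ethyl (2Z)-3-{6-hydroxy-3,4-dimethoxy-2-[(7-methoxy-2-oxo-2H-chromen-6-yl)oxy]phenyl}prop-2-enoate F4 to 6,7-dimethoxy-5-[(7-methoxy-2-oxo-2H-chromen-6-yl)oxy]-2H-chromen-2-one F5.
- BBr3 in CH2Cl2 would then cleave the three methyl ethers to give 11.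

Step 3 (palladium annulation).
- What may go wrong: attack could compete at the carbon between the two hydroxyls, giving the isomeric 7-aryloxy-5-hydroxycoumarin. A second annulation could occur on the remaining phenol. Turnover could be slow if the triol dissolves poorly or binds the catalyst.
- Fallback: fix the position of the new carbon at an aldehyde stage and close the lactone by olefination. It sets out from 3 and comes back to the route at 7.
- Vilsmeier–Haack formylation of 3 (POCl3, DMF, 0 °C → rt; aqueous NaOAc) should take place on the phloroglucinol-type ring para to a methoxy group, giving 2,4-dimethoxy-6-[(7-methoxy-2-oxo-2H-chromen-6-yl)oxy]benzaldehyde F6. The unwanted isomer formylated between the two methoxy groups is symmetric, so it should be easy to recognise and remove.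
- BCl3 (CH2Cl2, −78 → 0 °C) should cleave only the methyl ether chelated to the aldehyde, giving 2-hydroxy-4-methoxy-6-[(7-methoxy-2-oxo-2H-chromen-6-yl)oxy]benzaldehyde F7.
- Wittig olefination with Ph3P=CHCO2Et in N,N-diethylaniline at reflux should give ethyl (2E)-3-{2-hydroxy-4-methoxy-6-[(7-methoxy-2-oxo-2H-chromen-6-yl)oxy]phenyl}prop-2-enoate F8. In the hot medium this should isomerise and lactonise to 7-methoxy-5-[(7-methoxy-2-oxo-2H-chromen-6-yl)oxy]-2H-chromen-2-one F9.
- BBr3 in CH2Cl2 would then remove both methyl groups to give 7.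

Step 1 (Chan–Lam coupling).
- What may go wrong: the ortho-methoxy, weakly nucleophilic coumarin phenol may transmetalate and eliminate slowly. The boronic acid would then be consumed by protodeboronation, homocoupling and oxidation to the phenol before the ether forms.
- Fallback: replace the oxidative coupling by an Ullmann condensation with an aryl halide. It sets out from 1 and comes back to the route at 3.
- Compound 1 is heated with commercial 1-bromo-3,5-dimethoxybenzene, CuCl (monovalent copper), 2,2,6,6-tetramethylheptane-3,5-dione and Cs2CO3 in NMP at 120 °C to give 3 directly; this fallback makes no new compound (F0).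

**Further compounds**

F1 | step 4 | 3,4-dimethoxy-5-[(7-methoxy-2-oxo-2H-chromen-6-yl)oxy]benzaldehyde | COc1cc(C=O)cc(Oc2cc3ccc(=O)oc3cc2OC)c1OC
F2 | step 4 | 3,4-dimethoxy-5-[(7-methoxy-2-oxo-2H-chromen-6-yl)oxy]phenyl formate | COc1cc(OC=O)cc(Oc2cc3ccc(=O)oc3cc2OC)c1OC
F3 | step 4 | 6-(5-hydroxy-2,3-dimethoxyphenoxy)-7-methoxy-2H-chromen-2-one | COc1cc(O)cc(Oc2cc3ccc(=O)oc3cc2OC)c1OC
F4 | step 4 | ethyl (2Z)-3-{6-hydroxy-3,4-dimethoxy-2-[(7-methoxy-2-oxo-2H-chromen-6-yl)oxy]phenyl}prop-2-enoate | CCOC(=O)/C=C\c1c(O)cc(OC)c(OC)c1Oc1cc2ccc(=O)oc2cc1OC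
F5 | step 4 | 6,7-dimethoxy-5-[(7-methoxy-2-oxo-2H-chromen-6-yl)oxy]-2H-chromen-2-one | COc1cc2oc(=O)ccc2c(Oc2cc3ccc(=O)oc3cc2OC)c1OC
F6 | step 3 | 2,4-dimethoxy-6-[(7-methoxy-2-oxo-2H-chromen-6-yl)oxy]benzaldehyde | COc1cc(OC)c(C=O)c(Oc2cc3ccc(=O)oc3cc2OC)c1
F7 | step 3 | 2-hydroxy-4-methoxy-6-[(7-methoxy-2-oxo-2H-chromen-6-yl)oxy]benzaldehyde | COc1cc(O)c(C=O)c(Oc2cc3ccc(=O)oc3cc2OC)c1
F8 | step 3 | ethyl (2E)-3-{2-hydroxy-4-methoxy-6-[(7-methoxy-2-oxo-2H-chromen-6-yl)oxy]phenyl}prop-2-enoate | CCOC(=O)/C=C/c1c(O)cc(OC)cc1Oc1cc2ccc(=O)oc2cc1OC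
F9 | step 3 | 7-methoxy-5-[(7-methoxy-2-oxo-2H-chromen-6-yl)oxy]-2H-chromen-2-one | COc1cc(Oc2cc3ccc(=O)oc3cc2OC)c2ccc(=O)oc2c1
F0 | step 1 | none | none
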